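I looked at the excess first.

- south-west: starting material 20 mM; partner 50.0 mM; rival reagent 50.0 mM; time 40 min
- north: starting material 20 mM; partner 50.0 mM; rival reagent 50.0 mM; time 60 min

    target ⇌ isomer of the product (K1 = 30, k1 = 1.3 × 10⁻⁴ /s)
    starting material + rival reagent → side product (k2 = 0.0063 /M/s)
    starting material + partner → target (k3 = 0.014 /M/s)

- which of these there is most of at the end, counted by the starting material in it, south-west (isomer of the product / target / side product / starting material)
- which of these there is most of at the end, counted by the starting material in it, north (isomer of the product / target / side product / starting material)
- final amount of the leader among these, as a percentage of the starting material charged, in south-west
- final amount of the leader among these, as a percentage of the starting material charged, in north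

South-west and north had the same charges, with partner and rival reagent each at 2.50 times the starting material. So I held [partner] and [rival reagent] constant, which left [starting material] as the one concentration setting the order: pseudo-first-order decay down two branches. I set up three rows, each with its constant at the charge and the half-life of that step by itself, south-west:

- starting material to target: 0.0420 /min, 17 min
- starting material to side product: 0.0189 /min, 37 min
- target to isomer of the product, forward step: 0.00780 /min, 89 min

The first two rows compete for the same starting material, and the first is faster. At the charges, of each portion consumed, 69.0% goes to target; that fraction, the first row over the sum of the first two, is the branching share. Their sum, 0.0609 /min, gives starting material a half-life of 11.4 min.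

The third row is slower, but it drains target while target forms, and I dropped its way back, smaller by a factor of 30. The two steps in series gave target 51.0% in south-west and 47.5% in north. Side product's part of the consumed was 31.0%, and isomer in north came to 19.7%, so target led in both. The target branch uses 27.6% of the partner charge, so I expected these figures to read high.

The forecast gave target at 48% in south-west and target at 45.5% in north, lower than my figures, reasoning that "about two-thirds of the starting material goes down the productive route".

The flask gave target at 48.0% in south-west and target at 45.7% in north.

In north, target was made 8.16 times as fast as it was used up, each step taken net, at 11.1 min. In north at 60.0 min, with starting material at 4.64%, that ratio was 0.414, and isomer stood at 18.5%. Target plus isomer then made up 67.3% of the north products gathered over the whole run, less than the 69.0% I had reckoned at the charges, and partner stood at 74% of its charge.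

In the neighbour of north with 30 mM of partner, the branching share falls to 57.1%. With the two branch constants summing to 0.0441 /min, my reckoning gives side product 39.8% and target 38.6%, side product narrowly ahead. That flask ended with side product in the lead at 40.2%, and target at 35.3%.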